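4 questions hang on this flask, and the hard one is the last: what share of its charge the epsilon run has turned into E by 13 h.

| flask | J | L | time |
|---|---|---|---|
| delta | 80.0 mM | 0.800 mM |  |
| gamma | 40.0 mM | 0.800 mM |  |
| theta | 80.0 mM | 2.40 mM |  |
| beta | 40.0 mM | 0.800 mM |  |
| epsilon | 23.0 mM | 0.800 mM | 13 h |

| delta run: time / h | delta run: [E] / mM | gamma run: time / h | gamma run: [E] / mM | theta run: time / h | theta run: [E] / mM | beta run: time / h | beta run: [E] / mM |
|---|---|---|---|---|---|---|---|
| 1.9 | 6.9 | 1.9 | 4.1 | 1.9 | 22.6 | 1.9 | 2.3 |
| 3.7 | 18.0 | 3.7 | 6.9 | 3.7 | 40.8 | 3.7 | 6.0 |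
| 5.6 | 31.0 | 5.6 | 7.4 | 5.6 | 54.0 | 5.6 | 6.9 |
| 7.4 | 44.5 | 7.4 | 12.7 | 7.4 | 65.9 | 7.4 | 12.8 |
| 9.3 | 55.2 | 9.3 | 13.8 | 9.3 | 72.3 | 9.3 | 17.1 |
| 11 | 64.6 | 11 | 18.8 | 11 | 76.7 | 11 | 18.7 |
| 13 | 72.1 | 13 | 22.5 | 13 | 77.5 | 13 | 21.4 |

(readings scatter by 1 mM)

- reaction order in [J] at the outset, round the charge of the delta run, defined at two percent of the J turned into E (one fixed amount of E, the same in the runs compared)
- reaction order in [L] at the outset, round the charge of the delta run, defined at two percent of the J turned into E
- the gamma run starts with 40.0 mM less of J than the delta run, and with no E. Compared where both hold the same amount of J, once fifteen percent of what the gamma run was charged with has turned into E, is the gamma run faster, slower or alike (within a tenth)?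
- E in the epsilon run at 13 h, as a share of the J charged

- Overall: J -> E, with L as catalyst.
- Constant volume, constant temperature.
- An order is taken over about fifteen percent of the charge, up and down.

This is my own reckoning, in shares x of the charge and in the odds, x divided by the share still left, with the clocks taken from quick to slow.

The first clock is self-feeding (autocatalysis): the delta rate climbs up to 7.4 h while J falls. Between 11 h and 13 h, I set the delta run's climb in share equal to g times x times the share left:

g(delta) = 0.377 /h, a clock of 2.65 h

I take g to go with the charge:

g(gamma) = 0.188 /h, g(epsilon) = 0.108 /h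

The next clock is the catalyst's. The first theta reading stands clearest of the scatter; scaled down to the L of delta, it gives an early rate of 0.0582 /h. Yet from 7.4 h to 13 h, the mean share of gamma and beta, around 0.434, climbs 0.0411 /h, which is less than feeding supplies, at 0.0463 /h. That gap is a reading with the scatter in it, and I take the catalyst's work as faded by then.

After that the odds grow as exp(gt). Running gamma and beta back from their mean share 0.549 at 13 h gives a seed, the odds the catalyst leaves behind:

seed(gamma) = 0.105

E made later has less time to multiply, so seed = early rate / (f + g), where f is the fading rate, the share of the catalyst's work lost per hour: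

f = 0.366 /h, a clock of 2.73 h, about that of delta's feeding

Gamma's feeding clock is 5.32 h, and epsilon's is slower still at 9.26 h. Epsilon is therefore a small seed multiplying slowly.

First pass, with gamma's seed: 30.0 %.

Second round, with epsilon's own seed 0.123: 33.4 %.

The forecast gives orders of 1.1 in J and 1 in L, gamma slower, and 48 % for epsilon, by “the integrated logistic form, calibrated on gamma”. Its share is higher than mine.

The flask gives orders of 1.1 and 0.99, gamma slower, and 33.4 % for epsilon.

    L + J → E + L (70.56 /M/h)
    J + E → 2 E (4.500 /M/h)
    L → Oz (0.3672 /h)

L going to Oz holds the epsilon share down: the same epsilon run without that step reaches 71.2 %. Carried to delta, f gives a seed of 0.0784, so its odds reach even at 6.75 h, and the delta run's E comes to half its charge at 6.87 h.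

All runs are simulated with made-up constants.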